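**Plan**
1. Ring C is opened at C3–C4 (with the C2–H bond), which turns the flavanone into the achiral aldehyde–enol ether 15. This works because the C4 carbonyl carbon sits on ring A ortho to the O1 ether oxygen, and C2 is an O1- and aryl-bearing carbon next to the C3 methylene: ring C is the formal hydroacylation adduct of a C4 aldehyde across a C2=C3 aryl enol ether.
2. Further cuts: C4a–CHO and C6–prenyl (two ortho-lithiations), the enol ether =CH2 (ester methylenation), and the O1–acyl ester bond (ring A phenol 5 + ring B acid 8).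
3. Ring A regiochemistry is fixed at the start: the formyl group of 2,4,6-trihydroxybenzaldehyde leaves one chelated OH free and is then reduced to the C8 methyl, so that OH is O1 next to the methyl; prenyl enters between the two MOM ethers (C6), formyl at the last free carbon (C4a).
4. Forward order: ring A phenol → ester with ring B → enol ether → prenyl → formyl → closure of ring C at C3–C4 → deprotection.
5. Stereochemistry: the only stereocenter, C2 (S), is created in the ring closure by a chiral bisphosphine–rhodium catalyst (hydride delivery to one face of the enol ether); no base is used afterwards.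

Key step: step 8

Remark on the chemistry: the facial sense of the rhodium–bisphosphine catalyst on an aryl enol ether cannot be assigned in advance; DTBM-SEGPHOS is used in step 8 as the enantiomer for which a test run shows hydride delivery to the required face.

**Route**

Step 1
Reactants: 1 2,4,6-trihydroxybenzaldehyde
Product: 2 2-hydroxy-4,6-bis(methoxymethoxy)benzaldehyde
Conditions: MOMCl (2.1 equiv), i-Pr2NEt, CH2Cl2, 0 °C to rt
Reagents that add atoms: chloromethyl methyl ether, COCCl
Why: O-alkylation (MOM protection) should stop after two groups because the last ortho hydroxyl is hydrogen-bonded to the formyl oxygen, and the two ortho hydroxyls of 1 are equivalent, so no regiochemical question arises.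

Step 2
Reactants: 2 2-hydroxy-4,6-bis(methoxymethoxy)benzaldehyde
Product: 5 3,5-bis(methoxymethoxy)-2-methylphenol, via ethyl aryl carbonate 3 (not isolated), via ortho-quinone methide 4 (not isolated)
Conditions: ClCO2Et, Et3N, THF, 0 °C; then NaBH4, H2O, 0 °C to rt
Reagents that add atoms: none
Why: Reductive deoxygenation of a salicylaldehyde through an ortho-quinone methide: hydride reduces the formyl group of 3, the carbonate shifts to the benzylic oxygen and leaves to give 4, and a second hydride adds to the exocyclic carbon, so the old formyl carbon becomes the future C8 methyl beside the only free hydroxyl (future O1).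

Step 3
Reactants: 6 4-hydroxybenzoic acid
Product: 8 4-(triisopropylsilyloxy)benzoic acid, via bis-silylated benzoate 7 (not isolated)
Conditions: TIPSCl (2.2 equiv), imidazole, DMF, rt; then K2CO3 (1.1 equiv), THF/MeOH/H2O, rt; work-up at pH 4
Reagents that add atoms: triisopropylsilyl chloride, CC(C)[Si](Cl)(C(C)C)C(C)C
Why: Silylation of both acidic groups followed by selective hydrolysis of the much more labile silyl ester should leave the aryl silyl ether, a bulky group that does not direct lithiation on ring B later.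

Step 4
Reactants: 5 3,5-bis(methoxymethoxy)-2-methylphenol; 8 4-(triisopropylsilyloxy)benzoic acid
Product: 9 3,5-bis(methoxymethoxy)-2-methylphenyl 4-(triisopropylsilyloxy)benzoate
Conditions: DIC, DMAP (cat.), CH2Cl2, 0 °C to rt
Reagents that add atoms: none
Why: Steglich esterification of a phenol with one ortho substituent should be unproblematic and joins ring B to the future O1 with the future C2 at the ester oxidation level.

Step 5
Reactants: 9 3,5-bis(methoxymethoxy)-2-methylphenyl 4-(triisopropylsilyloxy)benzoate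
Product: 10 1,5-bis(methoxymethoxy)-2-methyl-3-({1-[4-(triisopropylsilyloxy)phenyl]ethenyl}oxy)benzene
Conditions: Cp2TiMe2 (2.5 equiv), toluene/THF, 70 °C, dark; filtration through basic alumina
Reagents that add atoms: dimethyltitanocene, C[Ti](C)(C1C=CC=C1)C1C=CC=C1
Why: Petasis methylenation of an aryl benzoate by the thermally formed titanocene methylidene should give the aryl 1-arylvinyl ether under non-acidic conditions that spare the MOM and silyl ethers and the acid-labile product.

Step 6
Reactants: 10 1,5-bis(methoxymethoxy)-2-methyl-3-({1-[4-(triisopropylsilyloxy)phenyl]ethenyl}oxy)benzene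
Product: 12 1,3-bis(methoxymethoxy)-4-methyl-2-(3-methylbut-2-en-1-yl)-5-({1-[4-(triisopropylsilyloxy)phenyl]ethenyl}oxy)benzene, via aryllithium 11 (not isolated)
Conditions: s-BuLi, TMEDA, THF, −78 °C; CuBr·SMe2 (10 mol %); prenyl bromide, −78 °C to 0 °C
Reagents that add atoms: prenyl bromide, CC(C)=CCBr
Why: Directed ortho-metalation should occur at the ring A hydrogen flanked by two chelating MOM ethers and not at the one beside the poorly coordinating, bulky enol ether oxygen (ring B carries only a non-directing silyl ether), and copper-catalysed SN2 allylation then places the prenyl group at the future C6.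

Step 7
Reactants: 12 1,3-bis(methoxymethoxy)-4-methyl-2-(3-methylbut-2-en-1-yl)-5-({1-[4-(triisopropylsilyloxy)phenyl]ethenyl}oxy)benzene
Product: 15 4,6-bis(methoxymethoxy)-3-methyl-5-(3-methylbut-2-en-1-yl)-2-({1-[4-(triisopropylsilyloxy)phenyl]ethenyl}oxy)benzaldehyde, via aryllithium 13 (not isolated), via lithium aminoalkoxide 14 (not isolated)
Conditions: s-BuLi, TMEDA, THF, −78 °C; DMF, −78 °C to 0 °C; H2O
Reagents that add atoms: N,N-dimethylformamide, CN(C)C=O
Why: Directed ortho-metalation at the last ring hydrogen, which lies between a MOM ether and the enol ether oxygen, should be kinetically preferred at low temperature over lateral deprotonation, and formylation with DMF followed by a non-acidic aqueous quench releases the aldehyde at the future C4 without harming the enol ether.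

Step 8
Reactants: 15 4,6-bis(methoxymethoxy)-3-methyl-5-(3-methylbut-2-en-1-yl)-2-({1-[4-(triisopropylsilyloxy)phenyl]ethenyl}oxy)benzaldehyde
Product: 16 (2S)-5,7-bis(methoxymethoxy)-8-methyl-6-(3-methylbut-2-en-1-yl)-2-[4-(triisopropylsilyloxy)phenyl]-2,3-dihydro-4H-chromen-4-one
Conditions: [Rh(cod)Cl]2 (2.5 mol %), DTBM-SEGPHOS (5.5 mol %, whichever enantiomer gives the 2S ketone), NaB[3,5-(CF3)2C6H3]4 (5 mol %), 4 Å MS, THF, 60 °C
Reagents that add atoms: none
Why: Proposed new method: cationic monovalent rhodium should add oxidatively into the formyl C–H of 15 to give an acyl rhodium hydride (trivalent rhodium), the tethered 1,1-disubstituted enol ether should insert into Rh–H with hydride going to the O- and aryl-bearing carbon (future C2) and rhodium to the terminal CH2 (future C3), and C–C reductive elimination from the resulting seven-membered acyl alkyl rhodacycle should form the C3–C4 bond; the reasoning is that the enol ether oxygen only replaces the benzylic CH2 of a known substrate type without changing the ring sizes of the metallacycles. The closest known reaction type is the rhodium/bisphosphine-catalysed enantioselective intramolecular hydroacylation of 1,1-disubstituted alkenes in ortho-allylbenzaldehydes (six-membered ketones) and in N-(1-substituted vinyl)indole-2-carbaldehydes (hydride delivered to the heteroatom-bearing alkene carbon). Ring C closes in a formal 6-endo-trig mode with respect to the alkene. The only new stereocenter, C2, is set in the hydride insertion, where the chiral bisphosphine selects the enol ether face (aryloxy tether against ring B aryl), so no stereochemical information is needed in 15. The step needs endo over exo regioselectivity (the exo path would require a tertiary alkyl rhodium and a five-membered benzofuranone, which the 1,1-disubstitution disfavours), hydroacylation over decarbonylation (helped by the intramolecular alkene, the weakly coordinating counter-ion and the hemilabile ortho ether oxygens) and chemoselectivity over the prenyl group (trisubstituted, meta to the formyl group and out of reach). The medium is neutral and aprotic, so the acid-labile enol ether survives until it reacts, the alkene has no allylic hydrogen and cannot isomerise, and the base-sensitive C2 centre of 16 is not exposed to conditions that open ring C.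

Step 9
Reactants: 16 (2S)-5,7-bis(methoxymethoxy)-8-methyl-6-(3-methylbut-2-en-1-yl)-2-[4-(triisopropylsilyloxy)phenyl]-2,3-dihydro-4H-chromen-4-one
Product: 18 (2S)-5,7-dihydroxy-2-(4-hydroxyphenyl)-8-methyl-6-(3-methylbut-2-en-1-yl)-2,3-dihydro-4H-chromen-4-one (5,7,4'-trihydroxy-8-methyl-6-prenylflavanone), via free 4'-phenol 17 (not isolated)
Conditions: KHF2, MeOH, rt; then HCl (ca. 2 M), MeOH, 35 °C
Reagents that add atoms: none
Why: Fluoride cleavage of the aryl silyl ether followed by acid-catalysed acetal exchange of the two MOM ethers with methanol should free the three phenols under mild acid, which should spare the prenyl alkene, and without base, so C2 is not epimerised through ring opening.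

**Compound list**
1 | 2,4,6-trihydroxybenzaldehyde | O=Cc1c(O)cc(O)cc1O | starting material
2 | 2-hydroxy-4,6-bis(methoxymethoxy)benzaldehyde | O=Cc1c(O)cc(OCOC)cc1OCOC | intermediate
3 | ethyl 2-formyl-3,5-bis(methoxymethoxy)phenyl carbonate | CCOC(=O)Oc1cc(OCOC)cc(OCOC)c1C=O | intermediate
4 | 3,5-bis(methoxymethoxy)-6-methylidenecyclohexa-2,4-dien-1-one | C=C1C(=O)C=C(OCOC)C=C1OCOC | intermediate
5 | 3,5-bis(methoxymethoxy)-2-methylphenol | Cc1c(O)cc(OCOC)cc1OCOC | intermediate
6 | 4-hydroxybenzoic acid | OC(=O)c1ccc(O)cc1 | starting material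
7 | triisopropylsilyl 4-(triisopropylsilyloxy)benzoate | CC(C)[Si](OC(=O)c1ccc(O[Si](C(C)C)(C(C)C)C(C)C)cc1)(C(C)C)C(C)C | intermediate
8 | 4-(triisopropylsilyloxy)benzoic acid | OC(=O)c1ccc(O[Si](C(C)C)(C(C)C)C(C)C)cc1 | intermediate
9 | 3,5-bis(methoxymethoxy)-2-methylphenyl 4-(triisopropylsilyloxy)benzoate | Cc1c(OC(=O)c2ccc(O[Si](C(C)C)(C(C)C)C(C)C)cc2)cc(OCOC)cc1OCOC | intermediate
10 | 1,5-bis(methoxymethoxy)-2-methyl-3-({1-[4-(triisopropylsilyloxy)phenyl]ethenyl}oxy)benzene | C=C(Oc1cc(OCOC)cc(OCOC)c1C)c1ccc(O[Si](C(C)C)(C(C)C)C(C)C)cc1 | intermediate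
11 | {2,6-bis(methoxymethoxy)-3-methyl-4-({1-[4-(triisopropylsilyloxy)phenyl]ethenyl}oxy)phenyl}lithium | C=C(Oc1cc(OCOC)c([Li])c(OCOC)c1C)c1ccc(O[Si](C(C)C)(C(C)C)C(C)C)cc1 | intermediate
12 | 1,3-bis(methoxymethoxy)-4-methyl-2-(3-methylbut-2-en-1-yl)-5-({1-[4-(triisopropylsilyloxy)phenyl]ethenyl}oxy)benzene | C=C(Oc1cc(OCOC)c(CC=C(C)C)c(OCOC)c1C)c1ccc(O[Si](C(C)C)(C(C)C)C(C)C)cc1 | intermediate
13 | {2,4-bis(methoxymethoxy)-5-methyl-3-(3-methylbut-2-en-1-yl)-6-({1-[4-(triisopropylsilyloxy)phenyl]ethenyl}oxy)phenyl}lithium | C=C(Oc1c([Li])c(OCOC)c(CC=C(C)C)c(OCOC)c1C)c1ccc(O[Si](C(C)C)(C(C)C)C(C)C)cc1 | intermediate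
14 | lithium (dimethylamino){2,4-bis(methoxymethoxy)-5-methyl-3-(3-methylbut-2-en-1-yl)-6-({1-[4-(triisopropylsilyloxy)phenyl]ethenyl}oxy)phenyl}methanolate | C=C(Oc1c(C(O[Li])N(C)C)c(OCOC)c(CC=C(C)C)c(OCOC)c1C)c1ccc(O[Si](C(C)C)(C(C)C)C(C)C)cc1 | intermediate
15 | 4,6-bis(methoxymethoxy)-3-methyl-5-(3-methylbut-2-en-1-yl)-2-({1-[4-(triisopropylsilyloxy)phenyl]ethenyl}oxy)benzaldehyde | C=C(Oc1c(C=O)c(OCOC)c(CC=C(C)C)c(OCOC)c1C)c1ccc(O[Si](C(C)C)(C(C)C)C(C)C)cc1 | intermediate
16 | (2S)-5,7-bis(methoxymethoxy)-8-methyl-6-(3-methylbut-2-en-1-yl)-2-[4-(triisopropylsilyloxy)phenyl]-2,3-dihydro-4H-chromen-4-one | CC(C)=CCc1c(OCOC)c(C)c2c(c1OCOC)C(=O)C[C@@H](c1ccc(O[Si](C(C)C)(C(C)C)C(C)C)cc1)O2 | intermediate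
17 | (2S)-2-(4-hydroxyphenyl)-5,7-bis(methoxymethoxy)-8-methyl-6-(3-methylbut-2-en-1-yl)-2,3-dihydro-4H-chromen-4-one | CC(C)=CCc1c(OCOC)c(C)c2c(c1OCOC)C(=O)C[C@@H](c1ccc(O)cc1)O2 | intermediate
18 | (2S)-5,7-dihydroxy-2-(4-hydroxyphenyl)-8-methyl-6-(3-methylbut-2-en-1-yl)-2,3-dihydro-4H-chromen-4-one | CC(C)=CCc1c(O)c(C)c2c(c1O)C(=O)C[C@@H](c1ccc(O)cc1)O2 | target

**Count**
Total steps: 9. Longest linear sequence: 8 steps (1, 2, 4, 5, 6, 7, 8, 9, from compound 1); step 3 is a one-step side branch.

**Steps most likely to fail**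

Step 8 (key step, new method). The acyl rhodium hydride may lose CO (decarbonylation), the hydride may insert with the opposite regiochemistry, or the facial selectivity may be poor. The fallback uses known chemistry, sets out from 15 and comes back at 16; it closes ring C at O1 and sets C2 by a catalytic aryl transfer. Mild hydrolysis of the enol ether (pyridinium p-toluenesulfonate, acetone/H2O, rt) should give 2-hydroxy-4,6-bis(methoxymethoxy)-3-methyl-5-(3-methylbut-2-en-1-yl)benzaldehyde F1. Excess ethynylmagnesium bromide (THF, 0 °C) should give 1-[2-hydroxy-4,6-bis(methoxymethoxy)-3-methyl-5-(3-methylbut-2-en-1-yl)phenyl]prop-2-yn-1-ol F2. MnO2 (CH2Cl2) should give the ynone 1-[2-hydroxy-4,6-bis(methoxymethoxy)-3-methyl-5-(3-methylbut-2-en-1-yl)phenyl]prop-2-yn-1-one F3, which should close by 6-endo-dig oxa-Michael addition (K2CO3, acetone) to 5,7-bis(methoxymethoxy)-8-methyl-6-(3-methylbut-2-en-1-yl)-4H-chromen-4-one F4. Rhodium-catalysed asymmetric 1,4-addition of 4-(triisopropylsilyloxy)phenylboronic acid ([Rh(OH)(cod)]2, electron-poor chiral biaryl bisphosphine, toluene/H2O) to F4 should then install ring B and the 2S centre and give 16.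

Step 7. The alkyllithium may deprotonate the doubly activated benzylic/allylic CH2 of the prenyl group or the aryl methyl instead of the ring, or add across the enol ether double bond. The fallback fixes the site of metalation with a halogen; it sets out from 12 and comes back at 15 through 13. Mild hydrolysis of the enol ether of 12 (pyridinium p-toluenesulfonate, acetone/H2O) should give 3,5-bis(methoxymethoxy)-2-methyl-4-(3-methylbut-2-en-1-yl)phenol F5. Iodination at its only free ring position, ortho to the hydroxyl (I2, morpholine, CH2Cl2, 0 °C), should give 2-iodo-3,5-bis(methoxymethoxy)-6-methyl-4-(3-methylbut-2-en-1-yl)phenol F6. Esterification with 8 (DIC, DMAP) should give 2-iodo-3,5-bis(methoxymethoxy)-6-methyl-4-(3-methylbut-2-en-1-yl)phenyl 4-(triisopropylsilyloxy)benzoate F7, and methylenation with Cp2TiMe2 should give 2-iodo-1,5-bis(methoxymethoxy)-4-methyl-6-(3-methylbut-2-en-1-yl)-3-({1-[4-(triisopropylsilyloxy)phenyl]ethenyl}oxy)benzene F8. Iodine–lithium exchange (n-BuLi, THF, −78 °C), which is much faster than deprotonation or addition, should give 13, and DMF then gives 15 as in step 7.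

Step 6. Lithiation may take place at the ring position beside the enol ether oxygen instead of between the MOM ethers, or the alkyllithium may add to the enol ether alkene. The fallback moves the prenylation ahead of enol ether formation; it sets out from 5 and comes back at 12. Silylation (TIPSCl, imidazole, DMF) should give [3,5-bis(methoxymethoxy)-2-methylphenoxy]triisopropylsilane F9. In F9 the bulky, non-coordinating silyl ether shields its neighbouring hydrogen, so s-BuLi/TMEDA (THF, −78 °C) should give only {2,6-bis(methoxymethoxy)-3-methyl-4-(triisopropylsilyloxy)phenyl}lithium F10. Prenyl bromide (CuBr·SMe2 cat.) should give [3,5-bis(methoxymethoxy)-2-methyl-4-(3-methylbut-2-en-1-yl)phenoxy]triisopropylsilane F11, and Bu4NF (THF, 0 °C) should then give the phenol F5 described above. Esterification with 8 (DIC, DMAP) should give 3,5-bis(methoxymethoxy)-2-methyl-4-(3-methylbut-2-en-1-yl)phenyl 4-(triisopropylsilyloxy)benzoate F12, and methylenation with Cp2TiMe2 gives 12.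

**Further compounds**
F1 | step 8 | 2-hydroxy-4,6-bis(methoxymethoxy)-3-methyl-5-(3-methylbut-2-en-1-yl)benzaldehyde | O=Cc1c(O)c(C)c(OCOC)c(CC=C(C)C)c1OCOC
F2 | step 8 | 1-[2-hydroxy-4,6-bis(methoxymethoxy)-3-methyl-5-(3-methylbut-2-en-1-yl)phenyl]prop-2-yn-1-ol | C#CC(O)c1c(O)c(C)c(OCOC)c(CC=C(C)C)c1OCOC
F3 | step 8 | 1-[2-hydroxy-4,6-bis(methoxymethoxy)-3-methyl-5-(3-methylbut-2-en-1-yl)phenyl]prop-2-yn-1-one | C#CC(=O)c1c(O)c(C)c(OCOC)c(CC=C(C)C)c1OCOC
F4 | step 8 | 5,7-bis(methoxymethoxy)-8-methyl-6-(3-methylbut-2-en-1-yl)-4H-chromen-4-one | CC(C)=CCc1c(OCOC)c(C)c2c(c1OCOC)C(=O)C=CO2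
F5 | step 7 | 3,5-bis(methoxymethoxy)-2-methyl-4-(3-methylbut-2-en-1-yl)phenol | Cc1c(O)cc(OCOC)c(CC=C(C)C)c1OCOC
F6 | step 7 | 2-iodo-3,5-bis(methoxymethoxy)-6-methyl-4-(3-methylbut-2-en-1-yl)phenol | Cc1c(O)c(I)c(OCOC)c(CC=C(C)C)c1OCOC
F7 | step 7 | 2-iodo-3,5-bis(methoxymethoxy)-6-methyl-4-(3-methylbut-2-en-1-yl)phenyl 4-(triisopropylsilyloxy)benzoate | Cc1c(OC(=O)c2ccc(O[Si](C(C)C)(C(C)C)C(C)C)cc2)c(I)c(OCOC)c(CC=C(C)C)c1OCOC
F8 | step 7 | 2-iodo-1,5-bis(methoxymethoxy)-4-methyl-6-(3-methylbut-2-en-1-yl)-3-({1-[4-(triisopropylsilyloxy)phenyl]ethenyl}oxy)benzene | C=C(Oc1c(I)c(OCOC)c(CC=C(C)C)c(OCOC)c1C)c1ccc(O[Si](C(C)C)(C(C)C)C(C)C)cc1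
F9 | step 6 | [3,5-bis(methoxymethoxy)-2-methylphenoxy]triisopropylsilane | Cc1c(O[Si](C(C)C)(C(C)C)C(C)C)cc(OCOC)cc1OCOC
F10 | step 6 | {2,6-bis(methoxymethoxy)-3-methyl-4-(triisopropylsilyloxy)phenyl}lithium | Cc1c(O[Si](C(C)C)(C(C)C)C(C)C)cc(OCOC)c([Li])c1OCOC
F11 | step 6 | [3,5-bis(methoxymethoxy)-2-methyl-4-(3-methylbut-2-en-1-yl)phenoxy]triisopropylsilane | Cc1c(O[Si](C(C)C)(C(C)C)C(C)C)cc(OCOC)c(CC=C(C)C)c1OCOC
F12 | step 6 | 3,5-bis(methoxymethoxy)-2-methyl-4-(3-methylbut-2-en-1-yl)phenyl 4-(triisopropylsilyloxy)benzoate | Cc1c(OC(=O)c2ccc(O[Si](C(C)C)(C(C)C)C(C)C)cc2)cc(OCOC)c(CC=C(C)C)c1OCOC
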